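The vessel before the meeting was closed, stirred and isothermal, with two earlier runs on the table and one new recipe to judge.

| setting | violet | teal | flask |
|---|---|---|---|
| substrate | 0.20 M | 0.20 M | 0.20 M |
| first nucleophile | 1.3 equiv | 3 equiv | 2.00 equiv |
| second nucleophile | 1.3 equiv | 1.3 equiv | 1.30 equiv |
| capture agent | 4 mM | 4 mM | 4.00 mM |
| remark | run made earlier | run made earlier |  |
| time |  |  | 40 h |

| run | time / h | target / % |
|---|---|---|
| violet | 4.00 | 6.7 |
| violet | 6.00 | 7.0 |
| violet | 10.0 | 10.7 |
| violet | 15.0 | 14.7 |
| violet | 20.0 | 12.7 |
| violet | 30.0 | 11.0 |
| teal | 4.00 | 11.0 |
| teal | 6.00 | 13.1 |
| teal | 10.0 | 19.7 |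
| teal | 15.0 | 21.9 |
| teal | 20.0 | 21.1 |
| teal | 30.0 | 18.5 |

(each reading ± 1 percentage point)

1. the moment within 40 h at which there is most target
2. the amount of target, in percent of the substrate charged, at that time

- what was read earlier has a scatter of 1 percentage point, one standard deviation
- a reading or a percentage of target counts all its forms, free or not

The first speaker observed that target rises and then falls in both runs. The highest reading stands at 15.0 h in each and the next highest at 20.0 h, so she placed the moment of most target in the new flask between those times.

The second speaker compared heights. From violet to teal, with the other charges the same, the first nucleophile charge grows 2.31-fold, but the summed target readings grow less, 1.68-fold. He therefore proposed n = 0.618, the logarithm of the ratio of sums over the logarithm of the charge ratio, an apparent order of target height in first nucleophile, itself a reading that carries the scatter.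

As keeper of the minutes, I made my own reckoning. I averaged the two top readings of each run, scaled each average to the new charge by the charge ratio raised to n, and took the mean of the two, which gives 17.3%.

The forecast stood at 18% at 15.5 h, a little above my figure, with an order of about 0.6, on the ground that “the first nucleophile mainly scales the height”.

The flask gives 16.6% at 17.7 h, so the forecast holds within its margins, and my figure lies 0.7 percentage points above the result, against a scatter of 1 point on a single reading.

    substrate + target ⇌ idle adduct, settled at all times (K = 8.60 M⁻¹)
    first nucleophile + open intermediate ⇌ target (K = 1.30 M⁻¹, k = 8.80 × 10⁻⁴ M⁻¹ s⁻¹)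
    open intermediate + capture agent → trapped intermediate (k = 1.90 × 10⁻⁴ M⁻¹ s⁻¹)
    substrate → open intermediate (k = 1.50 × 10⁻⁵ s⁻¹)
    second nucleophile + open intermediate → other capture product (k = 8.90 × 10⁻⁵ M⁻¹ s⁻¹)

At 40.0 h the capture of open intermediate by second nucleophile runs at 0.044 of the forward rate of the step to target, yet this flask then holds more other capture product, 49.5%, than target, 12.7%. In the scheme the step to target runs both ways and the capture runs one way.

For the same flask with 0.800 equiv of first nucleophile, a charge below those of both runs, n scales 16.6% down to an estimate of 9.42%. The computed best there is 8.26%.

The runs stem from a simulated flask for an exercise; scatter was added.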